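**Retrosynthetic overview**

1. The C19 chain is numbered from the pentyl CH3: ring carbons C6–C9 with O1 between C6 and C9, ester carbinol C10, alkene C18=C19. The laurate is put on O10 last; the 2,5-trans oxolane with threo C9/C10 oxygens is closed at O1–C9 by rhenium(VII) syn-oxidative cyclisation of a C6 alcohol onto an (E)-C9=C10 alkene.
2. That alkene is cut by Julia–Kocienski olefination into a C10–C19 phenyltetrazolyl sulfone (from 10-bromodec-1-ene) and the C9 lactol carbon of a C1–C9 furanose silylated at O7.
3. Feature on which the plan rests: C6–C9 (oxygen on C6 and C7, methylene C8, oxygen-bearing C9) is a 2-deoxy-L-threo-pentose with a butyl tail, and its furanose is the O1/C6–C9 oxolane. It is cut at C7–C8 into acetaldehyde and (S)-2-hydroxyheptanal, which an aldolase joins.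
4. (S)-2-Hydroxyheptanal comes from oct-1-en-3-ol by Sharpless kinetic resolution and ozonolysis.
5. Ring order: the lactol ring forms in the aldolase step, is opened in the olefination, and the same five atoms are closed again as the final oxolane in the rhenium step.

Key step: step 3

Assumption: an engineered 2-deoxyribose-5-phosphate aldolase that binds a lipophilic (S)-2-hydroxy aldehyde is taken to be obtainable by screening acetaldehyde-tolerant variants. Lactols and the methyl glycoside are handled as anomeric mixtures, which is harmless because C9 becomes an alkene carbon in step 9.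

**Route**

Step 1
Reactants: 1 rac-oct-1-en-3-ol
Product: 2 (S)-oct-1-en-3-ol (recovered slow-reacting enantiomer)
Conditions: Ti(OiPr)4 (cat.), D-(−)-DIPT (cat.), t-BuOOH (0.6 equiv), 4 Å MS, CH2Cl2, −20 °C
Reagents that add atoms: none
Why: Sharpless kinetic resolution (titanium–tartrate epoxidation): with D-(−)-DIPT the (R)-alcohol is epoxidised much faster, so running past half conversion should leave 2 in high enantiomeric purity, separable from the epoxy alcohol by distillation; this sets C6.

Step 2
Reactants: 2 (S)-oct-1-en-3-ol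
Product: 4 (S)-2-hydroxyheptanal, via secondary ozonide 3 (not isolated)
Conditions: O3, CH2Cl2, −78 °C; then Me2S, −78 °C → rt; concentrated and used at once
Reagents that add atoms: ozone, [O-][O+]=O
Why: Ozonolysis with reductive work-up (Criegee mechanism) cleaves only the vinyl group and leaves the carbinol centre untouched; the hydroxy aldehyde is not purified because it equilibrates with its hemiacetal dimer, which reopens in the aqueous medium of step 3.

Step 3
Reactants: 4 (S)-2-hydroxyheptanal; 5 acetaldehyde
Product: 7 (4S,5S)-5-pentyloxolane-2,4-diol (anomeric mixture), via open-chain aldol 6 (not isolated)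
Conditions: engineered 2-deoxyribose-5-phosphate aldolase (lysate or whole cells), acetaldehyde fed slowly, triethanolamine buffer pH 7.5, 10% DMSO, 25 °C; EtOAc extraction
Reagents that add atoms: none
Why: Proposed new method: the active-site lysine condenses with acetaldehyde 5 to an enamine that attacks the aldehyde carbon (C7) of 4, and hydrolysis of the iminium releases aldol 6 with the new C7–C8 bond; the closest known reaction type is the addition of acetaldehyde to short 2-hydroxy aldehydes (glyceraldehyde, lactaldehyde and L-configured analogues) by this aldolase to give 2-deoxypentoses, whereas a lipophilic seven-carbon L-type acceptor has not been shown and is expected to need a variant with an enlarged hydrophobic acceptor pocket. Aldol 6 then closes without a reagent by 5-exo-trig addition of the C6 hydroxyl to the C9 carbonyl (O1–C9), giving the furanose-type lactol 7. The new stereocentre C7 should be set as S by the enzyme, which presents one enamine face to the bound aldehyde (the 3S sense of the natural reaction) independently of the existing C6 centre; the anomeric carbon C9 forms as a mixture and is destroyed later. The step needs single addition and catalyst-controlled facial selectivity: the first is secured by the C6 hydroxyl, which masks the product aldehyde as the lactol so that it is not offered again as an acceptor, the second by the active site, provided 4 is free of its (R)-enantiomer, which the natural enzyme would take faster. Slow feeding of acetaldehyde limits its self-condensation and enzyme inactivation.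

Step 4
Reactants: 7 (4S,5S)-5-pentyloxolane-2,4-diol
Product: 8 (2S,3S)-5-methoxy-2-pentyloxolan-3-ol (methyl furanoside, anomeric mixture)
Conditions: MeOH, AcCl (cat.), 0 °C → rt; then Et3N
Reagents that add atoms: methanol, CO
Why: Fischer glycosidation: the 2-deoxy lactol ionises to its oxocarbenium ion under trace acid and is trapped by methanol; only a furanoside can form because no δ-hydroxyl exists, and C6/C7 are not involved.

Step 5
Reactants: 8 (2S,3S)-5-methoxy-2-pentyloxolan-3-ol
Product: 9 tert-butyl{[(2S,3S)-5-methoxy-2-pentyloxolan-3-yl]oxy}diphenylsilane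
Conditions: TBDPSCl, imidazole, DMAP (cat.), DMF, 40 °C
Reagents that add atoms: tert-butyl(chloro)diphenylsilane, CC(C)(C)[Si](Cl)(c1ccccc1)c1ccccc1
Why: Imidazole-promoted silylation of the single free hydroxyl (C7); TBDPS is chosen because it should survive the aqueous acid of step 6, the base of step 9 and the rhenium reagent of step 10.

Step 6
Reactants: 9 tert-butyl{[(2S,3S)-5-methoxy-2-pentyloxolan-3-yl]oxy}diphenylsilane
Product: 10 (4S,5S)-4-[(tert-butyldiphenylsilyl)oxy]-5-pentyloxolan-2-ol (anomeric mixture)
Conditions: AcOH/H2O (4:1), 50 °C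
Reagents that add atoms: water, O
Why: Acid-catalysed acetal hydrolysis: a 2-deoxyfuranoside is cleaved through its oxocarbenium ion in aqueous acetic acid, to which TBDPS ethers are stable.

Step 7
Reactants: 11 10-bromodec-1-ene; 12 1-phenyl-1H-tetrazole-5-thiol
Product: 13 5-(dec-9-en-1-ylsulfanyl)-1-phenyl-1H-tetrazole
Conditions: K2CO3, acetone, rt
Reagents that add atoms: none
Why: SN2 S-alkylation of the tetrazolyl thiolate by the primary bromide.

Step 8
Reactants: 13 5-(dec-9-en-1-ylsulfanyl)-1-phenyl-1H-tetrazole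
Product: 15 5-(dec-9-ene-1-sulfonyl)-1-phenyl-1H-tetrazole, via sulfoxide 14 (not isolated)
Conditions: (NH4)6Mo7O24·4H2O (cat.), 30% H2O2, EtOH, 0 °C → rt
Reagents that add atoms: hydrogen peroxide, OO
Why: Molybdate-catalysed peroxide oxidation of sulfide to sulfone through the sulfoxide; the peroxomolybdate oxidises sulfur and leaves the unactivated terminal alkene alone, which a peracid would not.

Step 9
Reactants: 10 (4S,5S)-4-[(tert-butyldiphenylsilyl)oxy]-5-pentyloxolan-2-ol; 15 5-(dec-9-ene-1-sulfonyl)-1-phenyl-1H-tetrazole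
Product: 17 (6S,7S,9E)-7-[(tert-butyldiphenylsilyl)oxy]nonadeca-9,18-dien-6-ol, via β-alkoxy sulfone adduct 16 (not isolated)
Conditions: 15 (2.5 equiv), KHMDS (2.4 equiv), DME, −60 °C; then 10, −60 °C → rt
Reagents that add atoms: none
Why: Julia–Kocienski olefination: the lactolate of 10 opens to the C9 aldehyde, the metalated sulfone adds, and Smiles rearrangement with loss of sulfur dioxide and tetrazolate gives the alkene, the phenyltetrazolyl sulfone with potassium in DME favouring the E isomer; the excess anion covers the lactol proton and C6/C7 are untouched.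

Step 10
Reactants: 17 (6S,7S,9E)-7-[(tert-butyldiphenylsilyl)oxy]nonadeca-9,18-dien-6-ol
Product: 19 (1R)-1-[(2R,4S,5S)-4-[(tert-butyldiphenylsilyl)oxy]-5-pentyloxolan-2-yl]dec-9-en-1-ol, via perrhenate ester 18 (not isolated)
Conditions: Re2O7, (CF3CO)2O, THF, rt, then evaporation; 17, CH2Cl2, 0 °C → rt; aq. NaHCO3/MeOH work-up
Reagents that add atoms: dirhenium heptoxide, O=[Re](=O)(=O)O[Re](=O)(=O)=O
Why: Rhenium(VII) oxidative cyclisation of a bishomoallylic alcohol (Kennedy type, trifluoroacetyl perrhenate variant): the C6 perrhenate ester adds its O–Re=O unit suprafacially across C9=C10 (5-exo, O1–C9), so the E alkene should give the threo C9/C10 pair and the ring should close 2,5-trans to the pentyl group (C9 R, C10 R), the C7 silyl ether being unable to chelate rhenium and the remote terminal alkene lacking a directing hydroxyl.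

Step 11
Reactants: 19 (1R)-1-[(2R,4S,5S)-4-[(tert-butyldiphenylsilyl)oxy]-5-pentyloxolan-2-yl]dec-9-en-1-ol; 20 dodecanoyl chloride
Product: 21 (1R)-1-[(2R,4S,5S)-4-[(tert-butyldiphenylsilyl)oxy]-5-pentyloxolan-2-yl]dec-9-en-1-yl dodecanoate
Conditions: pyridine, DMAP (cat.), CH2Cl2, 0 °C → rt
Reagents that add atoms: none
Why: DMAP-catalysed acylation (nucleophilic catalysis) of the only free hydroxyl, the hindered C10 carbinol.

Step 12
Reactants: 21 (1R)-1-[(2R,4S,5S)-4-[(tert-butyldiphenylsilyl)oxy]-5-pentyloxolan-2-yl]dec-9-en-1-yl dodecanoate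
Product: 22 (1R)-1-[(2R,4S,5S)-4-hydroxy-5-pentyloxolan-2-yl]dec-9-en-1-yl dodecanoate (target)
Conditions: TBAF, AcOH (1:1), THF, rt → 40 °C
Reagents that add atoms: none
Why: Fluoride-induced cleavage of the silyl ether (Si–F bond formation); acetic acid buffering protects the laurate, which is trans-disposed to and remote from O7, from hydrolysis or migration.

**Compound list**

1 | rac-oct-1-en-3-ol | C=CC(O)CCCCC | starting material
2 | (S)-oct-1-en-3-ol | C=C[C@@H](O)CCCCC | intermediate
3 | (1S)-1-(1,2,4-trioxolan-3-yl)hexan-1-ol (secondary ozonide, both epimers at the ring carbon) | O1COOC1[C@@H](O)CCCCC | intermediate (not isolated)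
4 | (S)-2-hydroxyheptanal | O=C[C@@H](O)CCCCC | intermediate
5 | acetaldehyde | CC=O | starting material
6 | (3S,4S)-3,4-dihydroxynonanal (open-chain aldol) | O=CC[C@H](O)[C@@H](O)CCCCC | intermediate (not isolated)
7 | (4S,5S)-5-pentyloxolane-2,4-diol (anomeric mixture) | OC1C[C@H](O)[C@H](CCCCC)O1 | intermediate
8 | (2S,3S)-5-methoxy-2-pentyloxolan-3-ol (anomeric mixture) | COC1C[C@H](O)[C@H](CCCCC)O1 | intermediate
9 | tert-butyl{[(2S,3S)-5-methoxy-2-pentyloxolan-3-yl]oxy}diphenylsilane | COC1C[C@H](O[Si](c2ccccc2)(c2ccccc2)C(C)(C)C)[C@H](CCCCC)O1 | intermediate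
10 | (4S,5S)-4-[(tert-butyldiphenylsilyl)oxy]-5-pentyloxolan-2-ol (anomeric mixture) | OC1C[C@H](O[Si](c2ccccc2)(c2ccccc2)C(C)(C)C)[C@H](CCCCC)O1 | intermediate
11 | 10-bromodec-1-ene | C=CCCCCCCCCBr | starting material
12 | 1-phenyl-1H-tetrazole-5-thiol | Sc1nnnn1-c1ccccc1 | starting material
13 | 5-(dec-9-en-1-ylsulfanyl)-1-phenyl-1H-tetrazole | C=CCCCCCCCCSc1nnnn1-c1ccccc1 | intermediate
14 | 5-(dec-9-ene-1-sulfinyl)-1-phenyl-1H-tetrazole | C=CCCCCCCCCS(=O)c1nnnn1-c1ccccc1 | intermediate (not isolated)
15 | 5-(dec-9-ene-1-sulfonyl)-1-phenyl-1H-tetrazole | C=CCCCCCCCCS(=O)(=O)c1nnnn1-c1ccccc1 | intermediate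
16 | (6S,7S)-7-[(tert-butyldiphenylsilyl)oxy]-10-[(1-phenyl-1H-tetrazol-5-yl)sulfonyl]nonadec-18-ene-6,9-diol (present as potassium alkoxide, mixture at C9/C10) | CCCCC[C@H](O)[C@@H](O[Si](c1ccccc1)(c1ccccc1)C(C)(C)C)CC(O)C(CCCCCCCC=C)S(=O)(=O)c1nnnn1-c1ccccc1 | intermediate (not isolated)
17 | (6S,7S,9E)-7-[(tert-butyldiphenylsilyl)oxy]nonadeca-9,18-dien-6-ol | CCCCC[C@H](O)[C@@H](O[Si](c1ccccc1)(c1ccccc1)C(C)(C)C)C/C=C/CCCCCCCC=C | intermediate
18 | (6S,7S,9E)-7-[(tert-butyldiphenylsilyl)oxy]nonadeca-9,18-dien-6-yl perrhenate | CCCCC[C@H](O[Re](=O)(=O)=O)[C@@H](O[Si](c1ccccc1)(c1ccccc1)C(C)(C)C)C/C=C/CCCCCCCC=C | intermediate (not isolated)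
19 | (1R)-1-[(2R,4S,5S)-4-[(tert-butyldiphenylsilyl)oxy]-5-pentyloxolan-2-yl]dec-9-en-1-ol | C=CCCCCCCC[C@@H](O)[C@H]1C[C@H](O[Si](c2ccccc2)(c2ccccc2)C(C)(C)C)[C@H](CCCCC)O1 | intermediate
20 | dodecanoyl chloride (lauroyl chloride) | CCCCCCCCCCCC(=O)Cl | starting material
21 | (1R)-1-[(2R,4S,5S)-4-[(tert-butyldiphenylsilyl)oxy]-5-pentyloxolan-2-yl]dec-9-en-1-yl dodecanoate | C=CCCCCCCC[C@@H](OC(=O)CCCCCCCCCCC)[C@H]1C[C@H](O[Si](c2ccccc2)(c2ccccc2)C(C)(C)C)[C@H](CCCCC)O1 | intermediate
22 | (1R)-1-[(2R,4S,5S)-4-hydroxy-5-pentyloxolan-2-yl]dec-9-en-1-yl dodecanoate | C=CCCCCCCC[C@@H](OC(=O)CCCCCCCCCCC)[C@H]1C[C@H](O)[C@H](CCCCC)O1 | target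

**Step count**

Total: 12 steps. Longest linear sequence: 10 steps (steps 1–6 and 9–12); the sulfone branch is 2 steps (7 and 8).

**Steps most likely to fail**

Step 3 (Proposed new method). The enzyme may bind the lipophilic L-type acceptor poorly or turn over slowly, lose facial control in the mismatched pairing, or be inactivated by acetaldehyde, whose self-condensation can take over. The fallback sets out from 4 and returns at 7. Indium-mediated Barbier allylation of the unprotected hydroxy aldehyde (In, allyl bromide, THF/H2O, rt) should, through chelation of indium by the α-hydroxyl and the carbonyl, give mainly the threo diol (4S,5S)-dec-1-ene-4,5-diol F1; the minor erythro diol would be removed at this stage. Ozonolysis of F1 (O3, CH2Cl2/MeOH, −78 °C; Me2S) gives the 3,4-dihydroxy aldehyde, which closes to lactol 7. This is the known allylation/ozonolysis homologation of free α-hydroxy aldehydes to 2-deoxy sugars.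

Step 10. Ring closure may show poor 2,5-trans/cis selectivity because of the bulky C7 silyloxy group next to the reacting alkoxide, and the acidic medium may erode the silyl ether. The fallback sets out from 17 and returns at 21, replacing steps 10 and 11. Shi epoxidation of the E alkene with the ketone catalyst enantiomeric to the D-fructose-derived one (Oxone, K2CO3, pH 10.5 buffer, MeCN/dimethoxymethane, 0 °C) spares the terminal alkene and should give, under reagent control, (6S,7S)-7-[(tert-butyldiphenylsilyl)oxy]-8-[(2S,3S)-3-(non-8-en-1-yl)oxiran-2-yl]octan-6-ol F2. Camphorsulfonic acid (CH2Cl2, 0 °C) then lets the C6 hydroxyl open the epoxide at C9 with inversion (5-exo) to the trans-oxolane carrying the erythro alcohol, (1S)-1-[(2R,4S,5S)-4-[(tert-butyldiphenylsilyl)oxy]-5-pentyloxolan-2-yl]dec-9-en-1-ol F3. Mitsunobu esterification with dodecanoic acid (PPh3, DIAD, toluene) inverts C10 and gives 21 directly.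

Step 9. The hindered sulfonyl carbanion may add slowly to a lactol that is mostly closed, the E selectivity may be incomplete, and the strongly basic medium may cause silyl migration or β-elimination in the ring-opened alkoxide. The fallback sets out from 10 and returns at 19, replacing steps 9 and 10, and needs no control of alkene geometry. Wittig methylenation of the lactol (Ph3PCH3Br, KOtBu, THF, 0 °C → rt) gives (6S,7S)-7-[(tert-butyldiphenylsilyl)oxy]dec-9-en-6-ol F4. Cobalt-catalysed aerobic oxidative cyclisation of this pent-4-en-1-ol (Mukaiyama type: Co(nmp)2, O2, t-BuOOH, iPrOH, 55 °C), known to give 2,5-trans products, should give [(2R,4S,5S)-4-[(tert-butyldiphenylsilyl)oxy]-5-pentyloxolan-2-yl]methanol F5. Oxidation (Dess–Martin periodinane, NaHCO3, CH2Cl2) gives (2R,4S,5S)-4-[(tert-butyldiphenylsilyl)oxy]-5-pentyloxolane-2-carbaldehyde F6. Chelation-controlled addition of non-8-en-1-ylmagnesium bromide (from 9-bromonon-1-ene; MgBr2·OEt2, CH2Cl2/Et2O, −78 °C) should favour the threo alcohol 19.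

**Further compounds**

F1 | step 3 | (4S,5S)-dec-1-ene-4,5-diol | C=CC[C@H](O)[C@@H](O)CCCCC
F2 | step 10 | (6S,7S)-7-[(tert-butyldiphenylsilyl)oxy]-8-[(2S,3S)-3-(non-8-en-1-yl)oxiran-2-yl]octan-6-ol | CCCCC[C@H](O)[C@@H](O[Si](c1ccccc1)(c1ccccc1)C(C)(C)C)C[C@@H]1O[C@H]1CCCCCCCC=C
F3 | step 10 | (1S)-1-[(2R,4S,5S)-4-[(tert-butyldiphenylsilyl)oxy]-5-pentyloxolan-2-yl]dec-9-en-1-ol | C=CCCCCCCC[C@H](O)[C@H]1C[C@H](O[Si](c2ccccc2)(c2ccccc2)C(C)(C)C)[C@H](CCCCC)O1
F4 | step 9 | (6S,7S)-7-[(tert-butyldiphenylsilyl)oxy]dec-9-en-6-ol | CCCCC[C@H](O)[C@@H](O[Si](c1ccccc1)(c1ccccc1)C(C)(C)C)CC=C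
F5 | step 9 | [(2R,4S,5S)-4-[(tert-butyldiphenylsilyl)oxy]-5-pentyloxolan-2-yl]methanol | OC[C@H]1C[C@H](O[Si](c2ccccc2)(c2ccccc2)C(C)(C)C)[C@H](CCCCC)O1
F6 | step 9 | (2R,4S,5S)-4-[(tert-butyldiphenylsilyl)oxy]-5-pentyloxolane-2-carbaldehyde | O=C[C@H]1C[C@H](O[Si](c2ccccc2)(c2ccccc2)C(C)(C)C)[C@H](CCCCC)O1
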